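The four carbons C3–C4–C5–C6 of the 1,2-dioxane are treated as a latent cyclobutene. A ketene–alkyne [2+2] cycloaddition closes that four-membered ring by joining the ethyl-bearing C4 to the C5 methylene (together with C3–C6), starting from but-1-yne and dichloroketene made in the flask. After C4 is set by asymmetric conjugate reduction, ozone cuts C3=C6 and inserts O1–O2, so the cyclobutene becomes the dioxane in the form of a bridged ozonide. Lewis-acid opening at the tertiary C6 with an alkenylstannane attaches the dienyl side chain axially, and a Wittig/oxa-Michael sequence installs the C3 acetic acid arm.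

Key step: step 1

Numbering used: O1–O2–C3(CH2CO2H)–C4(Et)–C5H2–C6(Et)(dienyl); side chain C7H=C8(Et)–C9H2–C10H(Et)–C11H=C12H–Et.

Remark on the chemistry (assumption): the sense of induction in step 3 is taken by analogy with 3-alkylcyclopent-2-enones and in step 6 by analogy with benzaldehyde; if a first run shows the opposite sense, the ligand antipode is used.

Step 1
Reactants: 1 but-1-yne; 2 trichloroacetyl chloride
Product: 4 4,4-dichloro-3-ethylcyclobut-2-en-1-one, via dichloroketene 3 (not isolated)
Conditions: Zn–Cu couple, Et2O/DME, 0 °C to 20 °C, slow addition of 2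
Reagents that add atoms: none
Why: Zinc dechlorinates 2 to dichloroketene 3, which adds to the alkyne in a thermal, strongly asynchronous ketene–alkyne [2+2] cycloaddition. The closest known reaction type is the dichloroketene–alkyne route to 3-alkylcyclobutenones. The four-membered ring closes in cycloaddition mode by two bonds: the CCl2 carbon to the ethyl-bearing alkyne carbon (the later C4–C5 bond) and the carbonyl carbon to the terminal CH (the later C3–C6 bond, which ozone cuts in step 5). No stereocentre is formed. The selectivity needed is regiochemical (carbonyl carbon to the terminal alkyne carbon); it is secured by attack of the unsubstituted, more nucleophilic alkyne terminus on the ketene carbonyl carbon, with positive charge building at the ethyl-substituted carbon. DME binds ZnCl2, and any chlorine-shifted isomer converges in step 2.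

Step 2
Reactants: 4 4,4-dichloro-3-ethylcyclobut-2-en-1-one
Product: 5 3-ethylcyclobut-2-en-1-one
Conditions: Zn dust, AcOH, TMEDA, EtOH, 0 °C to 20 °C
Reagents that add atoms: none
Why: Reductive dechlorination of the α,α-dichloroketone by zinc (zinc enolate, protonated by acetic acid) should remove both chlorines without opening the strained enone; no stereocentre is involved.

Step 3
Reactants: 5 3-ethylcyclobut-2-en-1-one
Product: 8 (3R)-3-ethylcyclobut-1-en-1-yl trifluoromethanesulfonate, via silyl enol ether 6 (not isolated), via lithium enolate 7 (not isolated)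
Conditions: CuCl (5 mol %), NaOt-Bu (5 mol %), (R)-p-tol-BINAP (5 mol %), Ph2SiH2, toluene, 0 °C; then MeLi, THF, −78 °C; then PhNTf2, −78 °C to 0 °C
Reagents that add atoms: N-phenylbis(trifluoromethanesulfonimide), O=S(=O)(N(c1ccccc1)S(=O)(=O)C(F)(F)F)C(F)(F)F
Why: Ligand-controlled asymmetric conjugate reduction by copper hydride delivers hydride to one face of the β-carbon and sets C4 (R); silicon traps the enolate on the C3 side only, and Si-to-Li exchange followed by O-triflation fixes that regiochemistry before proton exchange could racemise it.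

Step 4
Reactants: 8 (3R)-3-ethylcyclobut-1-en-1-yl trifluoromethanesulfonate
Product: 9 (3R)-1,3-diethylcyclobut-1-ene
Conditions: EtMgBr, Fe(acac)3 (5 mol %), THF/NMP, −30 °C; product kept as a pentane solution (volatile)
Reagents that add atoms: ethylmagnesium bromide, CC[Mg]Br
Why: Iron-catalysed Kumada-type cross-coupling of an alkenyl triflate with an alkyl Grignard reagent should install the C6 ethyl group; the allylic stereocentre C4 is not touched.

Step 5
Reactants: 9 (3R)-1,3-diethylcyclobut-1-ene
Product: 10 (5R)-1,5-diethyl-2,3,7-trioxabicyclo[2.2.1]heptane (ozonide; both bridgehead diastereomers)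
Conditions: O3, pentane, −78 °C; N2 purge; handled cold in solution
Reagents that add atoms: ozone, [O-][O+]=O
Why: Ozonolysis by the Criegee mechanism (1,3-dipolar cycloaddition, cycloreversion, recombination of the carbonyl oxide with the carbonyl tethered through C4–C5) should give the bridged ozonide, in which C3–O–O–C6 and C4–C5 already form the 1,2-dioxane ring; either sense of primary-ozonide cleavage gives the same ozonide, and C4 is untouched.

Step 6
Reactants: 11 (E)-pent-2-enal
Product: 12 (3R,4E)-hept-4-en-3-ol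
Conditions: Et2Zn, (+)-MIB [(2R)-3-exo-morpholinoisoborneol, 4 mol %], hexane, 0 °C
Reagents that add atoms: diethylzinc, CC[Zn]CC
Why: Amino-alcohol-catalysed enantioselective 1,2-addition of diethylzinc to the enal sets the carbinol centre (R) by ligand control.

Step 7
Reactants: 12 (3R,4E)-hept-4-en-3-ol
Product: 13 ethyl (3R,4E)-3-ethylhept-4-enoate
Conditions: MeC(OEt)3, EtCO2H (cat.), 140 °C, EtOH distilled off
Reagents that add atoms: triethyl orthoacetate, CC(OCC)(OCC)OCC
Why: Johnson–Claisen rearrangement through a chair transition state with the carbinol ethyl group equatorial transfers the C–O stereocentre suprafacially to the new C–C stereocentre (the later C10, R) and gives the E alkene.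

Step 8
Reactants: 13 ethyl (3R,4E)-3-ethylhept-4-enoate
Product: 14 (3R,4E)-3-ethylhept-4-enal
Conditions: i-Bu2AlH (1.05 equiv), CH2Cl2, −78 °C; aqueous potassium sodium tartrate
Reagents that add atoms: none
Why: Partial reduction of the ester at low temperature through a stable aluminium hemiacetal gives the aldehyde; the stereocentre is β to the carbonyl group and cannot epimerise.

Step 9
Reactants: 14 (3R,4E)-3-ethylhept-4-enal
Product: 15 (4R,5E)-4-ethyloct-5-en-1-yne
Conditions: dimethyl (1-diazo-2-oxopropyl)phosphonate, K2CO3, MeOH, 0 °C to 20 °C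
Reagents that add atoms: dimethyl (1-diazo-2-oxopropyl)phosphonate, COP(=O)(OC)C(=[N+]=[N-])C(C)=O
Why: Seyferth–Gilbert homologation in the Ohira–Bestmann variant converts the aldehyde into the terminal alkyne (C7 added) under mild base.

Step 10
Reactants: 15 (4R,5E)-4-ethyloct-5-en-1-yne
Product: 17 (1E,4R,5E)-2,4-diethyl-1-iodoocta-1,5-diene, via alkenylcopper 16 (not isolated)
Conditions: EtMgBr, CuBr·SMe2 (1:1), Et2O/Me2S, −45 °C to −25 °C; then I2, THF, −78 °C to 0 °C
Reagents that add atoms: ethylmagnesium bromide, CC[Mg]Br; iodine, II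
Why: syn-Carbocupration of the terminal alkyne puts ethyl on the internal carbon and copper on the terminal carbon, cis to each other, and iodinolysis with retention gives the iodide in which C9 is trans to iodine (the later E C7=C8 geometry).

Step 11
Reactants: 17 (1E,4R,5E)-2,4-diethyl-1-iodoocta-1,5-diene
Product: 19 tributyl[(1E,4R,5E)-2,4-diethylocta-1,5-dien-1-yl]stannane, via alkenyllithium 18 (not isolated)
Conditions: t-BuLi (2.1 equiv), Et2O, −78 °C; then Bu3SnCl, −78 °C to 20 °C
Reagents that add atoms: tributyltin chloride, CCCC[Sn](Cl)(CCCC)CCCC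
Why: Lithium–iodine exchange and stannylation both proceed with retention of the alkene geometry.

Step 12
Reactants: 10 (5R)-1,5-diethyl-2,3,7-trioxabicyclo[2.2.1]heptane; 19 tributyl[(1E,4R,5E)-2,4-diethylocta-1,5-dien-1-yl]stannane
Product: 21 (4R,6S)-6-[(1E,4R,5E)-2,4-diethylocta-1,5-dien-1-yl]-4,6-diethyl-1,2-dioxan-3-ol (C3 epimers, in equilibrium with its open hydroperoxy aldehyde form), via silyl peroxyacetal 20 (not isolated)
Conditions: TMSOTf (1.05 equiv), 2,6-di-tert-butyl-4-methylpyridine (0.3 equiv), CH2Cl2, −78 °C; then pyridine/MeOH quench and aqueous citric acid, 0 °C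
Reagents that add atoms: none
Why: Proposed new method: TMSOTf silylates the bridging ether oxygen of ozonide 10 and heterolyses its bond to the tertiary bridgehead C6, giving a six-membered peroxycarbenium ion (C6=O1+) that keeps the ring, the O–O bond and a silyl peroxyacetal at C3; the stannane attacks C6 through its tin-bearing carbon (β-stannyl cation at the fully substituted C8) and loses Bu3Sn+ with retention of the E geometry; the closest known reaction types are the Lewis-acid ionisation of ozonides and cyclic peroxyketals to peroxycarbenium ions trapped by allylsilanes and silyl enol ethers, and the ipso substitution of alkenylstannanes by oxocarbenium ions; C6 (S) is set by stereoelectronically preferred axial attack on the half-chair cation whose C4 ethyl group is pseudo-equatorial, which places the alkenyl group trans to the C4 ethyl group.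

Step 13
Reactants: 21 (4R,6S)-6-[(1E,4R,5E)-2,4-diethylocta-1,5-dien-1-yl]-4,6-diethyl-1,2-dioxan-3-ol
Product: 23 methyl 2-[(3S,4R,6S)-6-[(1E,4R,5E)-2,4-diethylocta-1,5-dien-1-yl]-4,6-diethyl-1,2-dioxan-3-yl]acetate, via hydroperoxy enoate 22 (not isolated)
Conditions: Ph3P=CHCO2Me, CH2Cl2, 0 °C to 20 °C; then Et2NH (cat.), CF3CH2OH, 20 °C
Reagents that add atoms: methyl (triphenylphosphoranylidene)acetate, COC(=O)C=P(c1ccccc1)(c1ccccc1)c1ccccc1
Why: Wittig olefination of the aldehyde tautomer gives the E-enoate 22, and reversible amine-catalysed 6-exo oxa-Michael addition of the tertiary hydroperoxide closes the dioxane through a chair with the C3 and C4 substituents both equatorial, setting C3 (S) trans to the C4 ethyl group.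

Step 14
Reactants: 23 methyl 2-[(3S,4R,6S)-6-[(1E,4R,5E)-2,4-diethylocta-1,5-dien-1-yl]-4,6-diethyl-1,2-dioxan-3-yl]acetate
Product: 24 2-[(3S,4R,6S)-6-[(1E,4R,5E)-2,4-diethylocta-1,5-dien-1-yl]-4,6-diethyl-1,2-dioxan-3-yl]acetic acid (target)
Conditions: LiOH, THF/H2O, 0 °C; then 1 M HCl to pH 3
Reagents that add atoms: lithium hydroxide (aqueous), [Li+].[OH-]
Why: Saponification of the methyl ester by acyl–oxygen cleavage at 0 °C should leave the dialkyl peroxide, the alkenes and all stereocentres untouched.

Compound list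
1 | but-1-yne | CCC#C | starting material
2 | trichloroacetyl chloride | ClC(Cl)(Cl)C(Cl)=O | starting material
3 | dichloroketene | ClC(Cl)=C=O | intermediate (not isolated)
4 | 4,4-dichloro-3-ethylcyclobut-2-en-1-one | CCC1=CC(=O)C1(Cl)Cl | intermediate
5 | 3-ethylcyclobut-2-en-1-one | CCC1=CC(=O)C1 | intermediate
6 | {[(3R)-3-ethylcyclobut-1-en-1-yl]oxy}diphenylsilane | CC[C@H]1C=C(O[SiH](c2ccccc2)c2ccccc2)C1 | intermediate (not isolated)
7 | lithium (3R)-3-ethylcyclobut-1-en-1-olate | CC[C@H]1C=C(O[Li])C1 | intermediate (not isolated)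
8 | (3R)-3-ethylcyclobut-1-en-1-yl trifluoromethanesulfonate | CC[C@H]1C=C(OS(=O)(=O)C(F)(F)F)C1 | intermediate
9 | (3R)-1,3-diethylcyclobut-1-ene | CC[C@H]1C=C(CC)C1 | intermediate
10 | (5R)-1,5-diethyl-2,3,7-trioxabicyclo[2.2.1]heptane | CCC12OOC(O1)[C@H](CC)C2 | intermediate
11 | (E)-pent-2-enal | CC/C=C/C=O | starting material
12 | (3R,4E)-hept-4-en-3-ol | CC/C=C/[C@H](O)CC | intermediate
13 | ethyl (3R,4E)-3-ethylhept-4-enoate | CC/C=C/[C@H](CC)CC(=O)OCC | intermediate
14 | (3R,4E)-3-ethylhept-4-enal | CC/C=C/[C@H](CC)CC=O | intermediate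
15 | (4R,5E)-4-ethyloct-5-en-1-yne | CC/C=C/[C@H](CC)CC#C | intermediate
16 | [(1E,4R,5E)-2,4-diethylocta-1,5-dien-1-yl]copper | CC/C=C/[C@H](CC)C/C(=C/[Cu])CC | intermediate (not isolated)
17 | (1E,4R,5E)-2,4-diethyl-1-iodoocta-1,5-diene | CC/C=C/[C@H](CC)C/C(=C/I)CC | intermediate
18 | [(1E,4R,5E)-2,4-diethylocta-1,5-dien-1-yl]lithium | CC/C=C/[C@H](CC)C/C(=C/[Li])CC | intermediate (not isolated)
19 | tributyl[(1E,4R,5E)-2,4-diethylocta-1,5-dien-1-yl]stannane | CC/C=C/[C@H](CC)C/C(=C/[Sn](CCCC)(CCCC)CCCC)CC | intermediate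
20 | {[(4R,6S)-6-[(1E,4R,5E)-2,4-diethylocta-1,5-dien-1-yl]-4,6-diethyl-1,2-dioxan-3-yl]oxy}trimethylsilane | CC/C=C/[C@H](CC)C/C(=C/[C@]1(CC)C[C@@H](CC)C(O[Si](C)(C)C)OO1)CC | intermediate (not isolated)
21 | (4R,6S)-6-[(1E,4R,5E)-2,4-diethylocta-1,5-dien-1-yl]-4,6-diethyl-1,2-dioxan-3-ol | CC/C=C/[C@H](CC)C/C(=C/[C@]1(CC)C[C@@H](CC)C(O)OO1)CC | intermediate
22 | methyl (2E,4R,6S,7E,10R,11E)-4,6,8,10-tetraethyl-6-hydroperoxytetradeca-2,7,11-trienoate | CC/C=C/[C@H](CC)C/C(=C/[C@](OO)(CC)C[C@@H](CC)/C=C/C(=O)OC)CC | intermediate (not isolated)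
23 | methyl 2-[(3S,4R,6S)-6-[(1E,4R,5E)-2,4-diethylocta-1,5-dien-1-yl]-4,6-diethyl-1,2-dioxan-3-yl]acetate | CC/C=C/[C@H](CC)C/C(=C/[C@]1(CC)C[C@@H](CC)[C@H](CC(=O)OC)OO1)CC | intermediate
24 | 2-[(3S,4R,6S)-6-[(1E,4R,5E)-2,4-diethylocta-1,5-dien-1-yl]-4,6-diethyl-1,2-dioxan-3-yl]acetic acid | CC/C=C/[C@H](CC)C/C(=C/[C@]1(CC)C[C@@H](CC)[C@H](CC(=O)O)OO1)CC | target

Total step count: 14
Longest linear sequence: 9 steps (steps 6–11, then 12–14)

Steps most likely to fail

1. Step 12 (Proposed new method). The ozonide may ionise in other modes (cycloreversion to carbonyl oxide and silylated aldehyde, O–O heterolysis with migration). The stannane may be protodestannylated, an open-chain cation may react with poor facial selectivity, or the new tertiary allylic C6–O bond may ionise again. The fallback uses known chemistry, sets out from cyclobutene 9 and iodide 17 and returns at ester 23. Ozonolysis of 9 with reductive work-up (O3, CH2Cl2, −78 °C; Me2S) should give (2R)-2-ethyl-4-oxohexanal F1. Aldehyde-selective Wittig olefination with Ph3P=CHCO2Me gives methyl (2E,4R)-4-ethyl-6-oxooct-2-enoate F2. Alkenyllithium 18 (from 17 and t-BuLi) adds to the ketone at −78 °C to give methyl (2E,4R,7E,10R,11E)-4,6,8,10-tetraethyl-6-hydroxytetradeca-2,7,11-trienoate F3 as both C6 epimers. Acid-catalysed perhydrolysis (50% H2O2, cat. H2SO4, Et2O, 0 °C) converts this through the allylic cation into hydroperoxide 22 and methyl (2E,4R,6R,7E,10R,11E)-4,6,8,10-tetraethyl-6-hydroperoxytetradeca-2,7,11-trienoate F4. Et2NH in CF3CH2OH closes both, and 23 is separated by chromatography from methyl 2-[(3S,4R,6R)-6-[(1E,4R,5E)-2,4-diethylocta-1,5-dien-1-yl]-4,6-diethyl-1,2-dioxan-3-yl]acetate F5. C6 is then not controlled, but the two are ring diastereomers and should be separable.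

2. Step 3. The strained enone may undergo 1,2-reduction or ring opening, the facial selectivity of hydride delivery may be low, or the enolate may racemise by proton exchange with ketone before triflation. The fallback sets out from 5 and returns at 8. Hydrogenation (H2, Pd/C, pentane) gives 3-ethylcyclobutan-1-one F6. Enantiotopic deprotonation with C2-symmetric lithium bis(1-phenylethyl)amide and LiCl (THF, −100 °C), followed by O-triflation with PhNTf2, gives 8; the amide antipode that gives the (R)-triflate is chosen by correlation with material from step 3.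

3. Step 13. The free hydroperoxide may oxidise the ylide, the aldehyde form may epimerise at C4 or fragment before olefination, or ring closure may show poor trans selectivity. The fallback sets out from 21 and returns at 23. Silylation of the hydroperoxide of the open form (TESCl, imidazole, DMF, 0 °C) gives (2R,4S,5E,8R,9E)-2,4,6,8-tetraethyl-4-[(triethylsilyl)peroxy]dodeca-5,9-dienal F7. Wittig olefination gives methyl (2E,4R,6S,7E,10R,11E)-4,6,8,10-tetraethyl-6-[(triethylsilyl)peroxy]tetradeca-2,7,11-trienoate F8. Fluoride (TBAF, AcOH, THF, 0 °C) then releases 22, which cyclises to 23 under Et2NH in CF3CH2OH.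

Further compounds
F1 | step 12 | (2R)-2-ethyl-4-oxohexanal | O=C[C@H](CC)CC(=O)CC
F2 | step 12 | methyl (2E,4R)-4-ethyl-6-oxooct-2-enoate | COC(=O)/C=C/[C@H](CC)CC(=O)CC
F3 | step 12 | methyl (2E,4R,7E,10R,11E)-4,6,8,10-tetraethyl-6-hydroxytetradeca-2,7,11-trienoate (C6 epimers) | CC/C=C/[C@H](CC)C/C(=C/C(O)(CC)C[C@@H](CC)/C=C/C(=O)OC)CC
F4 | step 12 | methyl (2E,4R,6R,7E,10R,11E)-4,6,8,10-tetraethyl-6-hydroperoxytetradeca-2,7,11-trienoate | CC/C=C/[C@H](CC)C/C(=C/[C@@](OO)(CC)C[C@@H](CC)/C=C/C(=O)OC)CC
F5 | step 12 | methyl 2-[(3S,4R,6R)-6-[(1E,4R,5E)-2,4-diethylocta-1,5-dien-1-yl]-4,6-diethyl-1,2-dioxan-3-yl]acetate | CC/C=C/[C@H](CC)C/C(=C/[C@@]1(CC)C[C@@H](CC)[C@H](CC(=O)OC)OO1)CC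
F6 | step 3 | 3-ethylcyclobutan-1-one | CCC1CC(=O)C1
F7 | step 13 | (2R,4S,5E,8R,9E)-2,4,6,8-tetraethyl-4-[(triethylsilyl)peroxy]dodeca-5,9-dienal | CC/C=C/[C@H](CC)C/C(=C/[C@](OO[Si](CC)(CC)CC)(CC)C[C@@H](CC)C=O)CC
F8 | step 13 | methyl (2E,4R,6S,7E,10R,11E)-4,6,8,10-tetraethyl-6-[(triethylsilyl)peroxy]tetradeca-2,7,11-trienoate | CC/C=C/[C@H](CC)C/C(=C/[C@](OO[Si](CC)(CC)CC)(CC)C[C@@H](CC)/C=C/C(=O)OC)CC
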